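Oak's bend cannot be nucleophile running out one for one: by 1.50 min it had used 0.183 M of electrophile, less than the 0.26 M of nucleophile charged, and yet its fall had bent.

| setting | oak | cedar | epsilon | delta |
|---|---|---|---|---|
| electrophile | 0.30 M | 0.30 M | 0.30 M | 0.30 M |
| nucleophile | 0.26 M | 0.78 M | 0.390 M | 0.390 M |
| free base | 0.090 M | 0.090 M | 0.0900 M | 0.140 M |
| remark | run made earlier | run made earlier |  |  |
| time |  |  | 10 min | 10 min |

- oak (time / min: electrophile / %, target / %): 0.500: 67, 27; 1.00: 47, 35; 1.50: 39, 40; 2.00: 34, 38; 2.50: 29, 37; 3.00: 22, 38; 4.00: 20, 34
- cedar (time / min: electrophile / %, target / %): 0.500: 27, 60; 1.00: 7, 71; 1.50: 3, 83; 2.00: 0, 81; 2.50: 0, 82; 3.00: 0, 79; 4.00: 0, 77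

(each reading ± 2 percentage points)

- no earlier run changes the charge of free base; that part of a forecast is a guess

- part of the electrophile that has reacted at the end, epsilon
- part of the electrophile that has reacted at the end, delta
- what raising the concentration of free base from its lowest to its highest value here does to the part of the electrophile that has reacted (changes below 5 percentage points count as none) (no change / it rises / it falls)

My reading is that each electrophile reacted sets acid free, and that this acid ties up a second nucleophile unless free base takes it. Call R the reach of a flask; for epsilon R = 80.0 %, which is nucleophile plus free base over twice the electrophile, the share of the charge its fast stage can turn over. Oak's R is 58.3 %, against 61.0 % reacted at the bend.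

Beyond its R oak's fall is slow: its electrophile went from 39 % to 20 % between 1.50 min and 4.00 min, which reads as a pseudo-first-order half-life of 2.59 min. With the bend at the same time as in oak, 10.3 % of what lies beyond R survives to 10 min. So I reckon 97.9 % reacted in epsilon, and, with R = 88.3 %, 98.8 % in delta.

The weak link is free base, which no earlier run varies. If delta's extra base counted for nothing, the two flasks would match; at full count the gap is 0.86 percentage points, less than the 5 points that counts as a change. I commit to no change either way.

The forecast gives 97 % and 98.5 %, slightly below my numbers, with no change: “Both are near the ceiling, so the change is under 5 points.”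

The flask gives 99.3 % in epsilon and 99.7 % in delta, so raising the free base brings no change, a change of 0.47 points.

    electrophile + nucleophile → acid set free + target (k = 0.0710 /M/s)
    nucleophile + acid set free ⇌ protonated nucleophile, settled at all times (K = 900 /M)
    acid set free + free base ⇌ salt of the base, settled at all times (K = 10000 /M)
    acid set free + target → side product A (k = 0.0760 /M/s)
    electrophile + target → side product B (k = 0.0240 /M/s)

In delta at 10.0 min, electrophile still has a half-life of 2.9 min by its path with target, shorter than the 10 min allowed. Side product B counts double in every percentage, so by 10.0 min in epsilon the nucleophile step had carried 76.5 % of the electrophile, less than R = 80.0 %.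

Now read delta early, at 2.5 min. Its R and the same tail give 91.0 % reacted; the neighbour flask gives 88.6 %, with 11.4 % of the electrophile left.

Readings and results come from a simulation from invented constants, noise included.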